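**Retrosynthetic overview**
1. Kukoamine A 20 comes from 19 by one global hydrogenation (two C=C, four O-benzyl). 19 comes from 17 by Boc removal.
2. 17 is cut at its two amide bonds into N4,N9-di-Boc-spermine 16 and two equivalents of the cinnamic active ester 10.
3. 10 comes from acid 7. The key C–C disconnection is at Cα=Cβ, giving aldehyde 3 and malonic acid 4 (Knoevenagel–Doebner, an intermolecular aldol-type condensation).
4. 16 comes from 1,4-diaminobutane 11 and two acrylonitrile 12 (double aza-Michael addition, Boc protection, nitrile hydrogenation).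
5. No ring is formed, since both benzene rings are bought in 1, and the target has no stereocentre.

Assumption: the target SMILES holds no stereocentre and no C=C bond, so kukoamine A is achiral and needs no enantiocontrol; half-reacted species of twofold reactions on symmetrical compounds are not numbered.

**Route**

Step 1
Reactants: 1 3,4-dihydroxybenzaldehyde; 2 benzyl bromide (2.4 equiv)
Product: 3 3,4-bis(benzyloxy)benzaldehyde
Conditions: K2CO3 (3 equiv), DMF, 60 °C, 6 h
Reagents that add atoms: benzyl bromide 2, BrCc1ccccc1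
Why: Williamson ether synthesis, in which both phenoxides displace the benzylic bromide (SN2) and mask the oxidation-prone catechol with groups that leave by hydrogenolysis at the end; no stereocentre is formed.

Step 2
Reactants: 3 3,4-bis(benzyloxy)benzaldehyde; 4 malonic acid (2 equiv)
Product: 7 (E)-3-[3,4-bis(benzyloxy)phenyl]acrylic acid, via aldol adduct 5 (not isolated), via benzylidenemalonic acid 6 (not isolated)
Conditions: pyridine, piperidine (0.1 equiv), 90 → 110 °C, 4 h; poured into cold 2 M HCl, filtered, recrystallised from EtOH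
Reagents that add atoms: malonic acid 4, OC(=O)CC(=O)O
Why: Knoevenagel–Doebner condensation, an intermolecular aldol-type addition of the malonic acid enolate to the non-enolisable aldehyde that forms the side-chain C–C bond, followed by dehydration and pyridine-promoted decarboxylation to the favoured E-alkene; the carbinol centre of 5 is transient and is erased.

Step 3
Reactants: 7 (E)-3-[3,4-bis(benzyloxy)phenyl]acrylic acid; 8 N-hydroxysuccinimide (1.1 equiv)
Product: 10 2,5-dioxopyrrolidin-1-yl (E)-3-[3,4-bis(benzyloxy)phenyl]acrylate, via O-acylisourea 9 (not isolated)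
Conditions: DCC (1.05 equiv), THF, 0 °C → rt, 16 h; urea filtered off, recrystallised from EtOAc/hexane
Reagents that add atoms: N-hydroxysuccinimide 8, ON1C(=O)CCC1=O
Why: Carbodiimide activation, in which DCC converts the acid into O-acylisourea 9 and N-hydroxysuccinimide intercepts it to give a crystalline, storable active ester; the E-alkene is untouched.

Step 4
Reactants: 11 1,4-diaminobutane; 12 acrylonitrile (2.05 equiv)
Product: 13 N,N'-bis(2-cyanoethyl)-1,4-diaminobutane
Conditions: EtOH, 0 °C (dropwise addition) → rt, 18 h; concentrated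
Reagents that add atoms: acrylonitrile 12, C=CC#N
Why: Double aza-Michael addition (cyanoethylation), in which each primary amine adds once quickly in protic solvent while a second addition at the more hindered secondary amine is much slower at or below rt.

Step 5
Reactants: 13 N,N'-bis(2-cyanoethyl)-1,4-diaminobutane; 14 di-tert-butyl dicarbonate (2.2 equiv)
Product: 15 di-tert-butyl butane-1,4-diylbis[(2-cyanoethyl)carbamate]
Conditions: CH2Cl2, 0 °C → rt, 12 h; silica chromatography
Reagents that add atoms: di-tert-butyl dicarbonate 14, CC(C)(C)OC(=O)OC(=O)OC(C)(C)C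
Why: Boc carbamate formation at the two secondary amines leaves the nitriles alone and gives a neutral compound that chromatography frees of mono- or tris-cyanoethylated material from step 4.

Step 6
Reactants: 15 di-tert-butyl butane-1,4-diylbis[(2-cyanoethyl)carbamate]
Product: 16 di-tert-butyl butane-1,4-diylbis[(3-aminopropyl)carbamate] (N4,N9-di-Boc-spermine)
Conditions: H2 (3.5 bar), Raney Ni, 7 M NH3 in MeOH, rt, 24 h; filtered through Celite
Reagents that add atoms: none
Why: Heterogeneous catalytic hydrogenation of the nitriles to primary amines, in which excess ammonia keeps the imine intermediates from condensing to secondary amines and the Boc groups are inert.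

Step 7
Reactants: 10 2,5-dioxopyrrolidin-1-yl (E)-3-[3,4-bis(benzyloxy)phenyl]acrylate (2.1 equiv); 16 N4,N9-di-Boc-spermine
Product: 17 N4,N9-di-Boc-N1,N12-bis[(E)-3,4-bis(benzyloxy)cinnamoyl]spermine
Conditions: Et3N (2.2 equiv), CH2Cl2, 0 °C → rt, 12 h; aq NaHCO3 wash, silica chromatography
Reagents that add atoms: none
Why: Aminolysis of an active ester (amide bond formation), regiospecific because only the two terminal primary amines of 16 are free and the inner nitrogens are carbamates.

Step 8
Reactants: 17 N4,N9-di-Boc-N1,N12-bis[(E)-3,4-bis(benzyloxy)cinnamoyl]spermine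
Product: 19 N1,N12-bis[(E)-3,4-bis(benzyloxy)cinnamoyl]spermine, via bis-hydrochloride salt 18 (not isolated)
Conditions: 4 M HCl in dioxane (10 equiv), CH2Cl2, 0 °C → rt, 3 h; then 1 M aq NaOH, extraction with CH2Cl2/i-PrOH 9:1; used at once
Reagents that add atoms: none
Why: Acidolytic Boc cleavage, which aryl benzyl ethers and cinnamamides survive at rt, with free-basing done on the lipophilic protected compound so that base never meets a free catechol.

Step 9
Reactants: 19 N1,N12-bis[(E)-3,4-bis(benzyloxy)cinnamoyl]spermine
Product: 20 kukoamine A [N1,N12-bis(3,4-dihydroxyhydrocinnamoyl)spermine]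
Conditions: H2 (3 bar), 20% Pd(OH)2/C, degassed THF–MeOH 1:1, rt, 16 h; filtered through Celite under Ar, evaporated
Reagents that add atoms: none
Why: Catalytic hydrogenation and hydrogenolysis in one operation saturate both cinnamoyl C=C bonds and cleave the four O-benzyl ethers, so the neutral target is obtained by filtration and evaporation; no stereocentre arises.

**Compound list**
1 | 3,4-dihydroxybenzaldehyde | O=Cc1ccc(O)c(O)c1 | starting material
2 | benzyl bromide | BrCc1ccccc1 | starting material
3 | 3,4-bis(benzyloxy)benzaldehyde | O=Cc1ccc(OCc2ccccc2)c(OCc2ccccc2)c1 | intermediate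
4 | malonic acid | OC(=O)CC(=O)O | starting material
5 | aldol adduct, 2-{[3,4-bis(benzyloxy)phenyl](hydroxy)methyl}malonic acid (racemic, not isolated) | OC(c1ccc(OCc2ccccc2)c(OCc2ccccc2)c1)C(C(=O)O)C(=O)O | intermediate
6 | 2-[3,4-bis(benzyloxy)benzylidene]malonic acid (not isolated) | OC(=O)C(=Cc1ccc(OCc2ccccc2)c(OCc2ccccc2)c1)C(=O)O | intermediate
7 | (E)-3-[3,4-bis(benzyloxy)phenyl]acrylic acid | OC(=O)/C=C/c1ccc(OCc2ccccc2)c(OCc2ccccc2)c1 | intermediate
8 | N-hydroxysuccinimide | ON1C(=O)CCC1=O | starting material
9 | O-acylisourea from 7 and DCC (not isolated) | O=C(/C=C/c1ccc(OCc2ccccc2)c(OCc2ccccc2)c1)OC(=NC1CCCCC1)NC1CCCCC1 | intermediate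
10 | 2,5-dioxopyrrolidin-1-yl (E)-3-[3,4-bis(benzyloxy)phenyl]acrylate | O=C(/C=C/c1ccc(OCc2ccccc2)c(OCc2ccccc2)c1)ON1C(=O)CCC1=O | intermediate
11 | 1,4-diaminobutane (putrescine) | NCCCCN | starting material
12 | acrylonitrile | C=CC#N | starting material
13 | N,N'-bis(2-cyanoethyl)-1,4-diaminobutane | N#CCCNCCCCNCCC#N | intermediate
14 | di-tert-butyl dicarbonate | CC(C)(C)OC(=O)OC(=O)OC(C)(C)C | starting material
15 | di-tert-butyl butane-1,4-diylbis[(2-cyanoethyl)carbamate] | N#CCCN(C(=O)OC(C)(C)C)CCCCN(C(=O)OC(C)(C)C)CCC#N | intermediate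
16 | di-tert-butyl butane-1,4-diylbis[(3-aminopropyl)carbamate] (N4,N9-di-Boc-spermine) | NCCCN(C(=O)OC(C)(C)C)CCCCN(C(=O)OC(C)(C)C)CCCN | intermediate
17 | N4,N9-di-Boc-N1,N12-bis[(E)-3,4-bis(benzyloxy)cinnamoyl]spermine | O=C(/C=C/c1ccc(OCc2ccccc2)c(OCc2ccccc2)c1)NCCCN(C(=O)OC(C)(C)C)CCCCN(C(=O)OC(C)(C)C)CCCNC(=O)/C=C/c1ccc(OCc2ccccc2)c(OCc2ccccc2)c1 | intermediate
18 | N1,N12-bis[(E)-3,4-bis(benzyloxy)cinnamoyl]spermine bis-hydrochloride (not isolated) | O=C(/C=C/c1ccc(OCc2ccccc2)c(OCc2ccccc2)c1)NCCCNCCCCNCCCNC(=O)/C=C/c1ccc(OCc2ccccc2)c(OCc2ccccc2)c1.Cl.Cl | intermediate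
19 | N1,N12-bis[(E)-3,4-bis(benzyloxy)cinnamoyl]spermine | O=C(/C=C/c1ccc(OCc2ccccc2)c(OCc2ccccc2)c1)NCCCNCCCCNCCCNC(=O)/C=C/c1ccc(OCc2ccccc2)c(OCc2ccccc2)c1 | intermediate
20 | kukoamine A | O=C(CCc1ccc(O)c(O)c1)NCCCNCCCCNCCCNC(=O)CCc1ccc(O)c(O)c1 | target

**Step count**
Total steps: 9. The route is convergent, with steps 1–3 and steps 4–6 meeting at step 7.
Longest linear sequence: 6 steps (1→2→3→7→8→9, or 4→5→6→7→8→9).

**Three steps most likely to fail**

Step 6 (nitrile hydrogenation). The risks are secondary-amine coupling products, incomplete reduction and variable Raney Ni activity. The fallback avoids nitriles altogether, sets out from 11 and comes back at 16. 1,4-Diaminobutane 11 is acylated at both ends with purchased N-Cbz-β-alanine N-hydroxysuccinimide ester F1 (Et3N, CH2Cl2) to give N,N'-(butane-1,4-diyl)bis[3-(benzyloxycarbonylamino)propanamide] F2. BH3·THF at reflux, followed by MeOH/HCl and a basic work-up, reduces only the two amide carbonyls and gives N1,N12-di-Cbz-spermine F3. Boc2O 14 caps the two inner amines to give N1,N12-di-Cbz-N4,N9-di-Boc-spermine F4. H2 over Pd/C in MeOH then removes the Cbz groups and delivers 16.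

Step 9 (global hydrogenation in the presence of free secondary amines). The risks are slow debenzylation through amine binding to Pd and air oxidation of the basic catechol product. The fallback reverses the order of the deprotections, sets out from 17 and comes back at 20. Compound 17, whose amines are still carbamates, is hydrogenated (H2, 10% Pd/C, THF–MeOH) to N4,N9-di-Boc-kukoamine A F5, a neutral compound that can be chromatographed. 4 M HCl in dioxane then gives kukoamine A dihydrochloride F6, which precipitates and is filtered off. Exactly 2.0 equiv of NaOMe in degassed MeOH at 0 °C under Ar releases 20, and the residue is taken up in dry EtOH to leave the inorganic salt behind. This neutralisation is delicate, because the catechol OH and the secondary ammonium groups have similar acidity.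

Step 4 (bis-cyanoethylation). The risk is a statistical mixture of mono-, bis- and tris-adducts that lowers the throughput of the whole amine arm. The fallback replaces protecting-group control by kinetic chemoselectivity, sets out from 10 and comes back at 19. Purchased spermine F7 is held dilute in CH2Cl2 at −20 °C and 10 (2.0 equiv) is added slowly. The mild, bulky active ester acylates the two unhindered primary amines faster than the inner secondary ones. Compound 19 is purified on silica with CH2Cl2/MeOH/NH3, which makes steps 4–8 unnecessary.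

**Further compounds**
F1 | step 6 | N-Cbz-β-alanine N-hydroxysuccinimide ester (purchased) | O=C(CCNC(=O)OCc1ccccc1)ON1C(=O)CCC1=O
F2 | step 6 | N,N'-(butane-1,4-diyl)bis[3-(benzyloxycarbonylamino)propanamide] | O=C(CCNC(=O)OCc1ccccc1)NCCCCNC(=O)CCNC(=O)OCc1ccccc1
F3 | step 6 | N1,N12-di-Cbz-spermine | O=C(NCCCNCCCCNCCCNC(=O)OCc1ccccc1)OCc1ccccc1
F4 | step 6 | N1,N12-di-Cbz-N4,N9-di-Boc-spermine | O=C(NCCCN(C(=O)OC(C)(C)C)CCCCN(C(=O)OC(C)(C)C)CCCNC(=O)OCc1ccccc1)OCc1ccccc1
F5 | step 9 | N4,N9-di-Boc-kukoamine A | O=C(CCc1ccc(O)c(O)c1)NCCCN(C(=O)OC(C)(C)C)CCCCN(C(=O)OC(C)(C)C)CCCNC(=O)CCc1ccc(O)c(O)c1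
F6 | step 9 | kukoamine A dihydrochloride | O=C(CCc1ccc(O)c(O)c1)NCCCNCCCCNCCCNC(=O)CCc1ccc(O)c(O)c1.Cl.Cl
F7 | step 4 | spermine (purchased) | NCCCNCCCCNCCCN
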